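**Retrosynthetic overview**

- The route rests on one feature: C7 is the β-carbon of the 6,7-trans-fused α-methylene-γ-butyrolactone (ring O–C6–C7–C11–C12, exocyclic C11=C13) on the ten-membered carbocycle C1–C10, and the neighbouring C8–C9 threo diol has the configuration of D-tartaric acid.
- Key disconnection C7–C8: a C8 dioxolan-4-yl radical, released by cathodic decarboxylation of an N-acyloxyphthalimide, adds to C7 of a 3-(phenylsulfonylmethyl)butenolide and expels the sulfonyl group from C13. This closes the carbocycle last and unveils the methylene; the lactone ring is made before it by ring-closing metathesis.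
- The open chain is built linearly from D-threitol acetonide: ynoate and syn-methylcupration (Z C1=C10), asymmetric propargylation (C2), carboalumination–iodination (E C4=C5), asymmetric Nozaki–Hiyama–Kishi coupling with acrolein (C6).
- Two changes protect the sensitive butenolide: C2 is carried as the acetate the target bears, and the carboxyl lost in the key step is carried as CH2OTBS and oxidised only after the butenolide exists. Endgame: acetonide off, O9 acetate, O8 angelate.

Key step: step 18

Assumptions: germacrane numbering is used for all compounds, and (−)-2,3-O-isopropylidene-D-threitol is taken as a purchasable starting material. The catalyst enantiomer named in step 8 is that expected by analogy with simple aldehydes; the antipode would be used if the sense proved opposite. In step 11 the ligand enantiomer is chosen to deliver 16.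

**Step 1**
Reactants: 1 (−)-2,3-O-isopropylidene-D-threitol
Product: 2 [(4R,5R)-5-{[(tert-butyldimethylsilyl)oxy]methyl}-2,2-dimethyl-1,3-dioxolan-4-yl]methanol
Conditions: NaH (1.0 equiv), THF, 0 °C; TBSCl (1.0 equiv), rt
Reagents that add atoms: tert-butyldimethylsilyl chloride, CC(C)(C)[Si](C)(C)Cl
Why: Monodeprotonation of the C2-symmetric diol gives a monoalkoxide that is O-silylated once; the two hydroxymethyl groups are equivalent, so no regiochemical question arises.

**Step 2**
Reactants: 2 mono-TBS ether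
Product: 3 (4S,5R)-5-{[(tert-butyldimethylsilyl)oxy]methyl}-2,2-dimethyl-1,3-dioxolane-4-carbaldehyde
Conditions: Dess–Martin periodinane, pyridine, CH2Cl2, 0 °C → rt
Reagents that add atoms: none
Why: Dess–Martin oxidation of the primary alcohol gives the future C10 aldehyde under buffered conditions, and the trans-dioxolane is the thermodynamically preferred arrangement should any enolisation occur.

**Step 3**
Reactants: 3 aldehyde
Product: 4 tert-butyl{[(4R,5R)-5-(2,2-dibromoethenyl)-2,2-dimethyl-1,3-dioxolan-4-yl]methoxy}dimethylsilane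
Conditions: CBr4, PPh3, Zn dust, CH2Cl2, rt (ylide preformed); then 3, 0 °C → rt
Reagents that add atoms: carbon tetrabromide, BrC(Br)(Br)Br
Why: Corey–Fuchs dibromo-olefination (Wittig reaction of Ph3P=CBr2) attaches the future C1, and the zinc-modified neutral conditions spare acetonide and silyl ether.

**Step 4**
Reactants: 4 dibromoalkene
Product: 6 methyl 3-[(4R,5R)-5-{[(tert-butyldimethylsilyl)oxy]methyl}-2,2-dimethyl-1,3-dioxolan-4-yl]prop-2-ynoate, via lithium acetylide 5 (not isolated)
Conditions: n-BuLi (2.1 equiv), THF, −78 °C; then ClCO2Me, −78 → −20 °C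
Reagents that add atoms: methyl chloroformate, COC(=O)Cl
Why: The second stage of the Corey–Fuchs sequence (bromine–lithium exchange and elimination) gives the lithium acetylide, which is C-acylated by the chloroformate to bring in C2 at the ester oxidation level.

**Step 5**
Reactants: 6 ynoate
Product: 7 methyl (2Z)-3-[(4R,5R)-5-{[(tert-butyldimethylsilyl)oxy]methyl}-2,2-dimethyl-1,3-dioxolan-4-yl]but-2-enoate
Conditions: Me2CuLi (from MeLi and CuI), THF, −78 °C; MeOH at −78 °C, then aq NH4Cl
Reagents that add atoms: lithium dimethylcuprate (made from methyllithium, [Li]C, and CuI), [Li+].C[Cu-]C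
Why: Syn carbocupration of the ynoate with protonation at low temperature places the C14 methyl and the new C1–H on the same side, so C9 and the ester carbon end up cis (Z); the acetal oxygen is too poor a leaving group for SN2′ allene formation.

**Step 6**
Reactants: 7 Z-enoate
Product: 8 (2Z)-3-[(4R,5R)-5-{[(tert-butyldimethylsilyl)oxy]methyl}-2,2-dimethyl-1,3-dioxolan-4-yl]but-2-en-1-ol
Conditions: DIBAL-H (2.2 equiv), CH2Cl2, −78 °C; Rochelle salt work-up
Reagents that add atoms: none
Why: 1,2-Reduction of the enoate by DIBAL-H gives the allylic alcohol without touching the alkene geometry, the acetonide or the silyl ether.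

**Step 7**
Reactants: 8 Z-allylic alcohol
Product: 9 (2Z)-3-[(4R,5R)-5-{[(tert-butyldimethylsilyl)oxy]methyl}-2,2-dimethyl-1,3-dioxolan-4-yl]but-2-enal
Conditions: Dess–Martin periodinane, pyridine, CH2Cl2, 0 °C; used at once
Reagents that add atoms: none
Why: Buffered Dess–Martin oxidation of the allylic alcohol at 0 °C with immediate use should keep the Z-enal from isomerising.

**Step 8**
Reactants: 9 Z-enal; 10 allenylboronic acid pinacol ester
Product: 11 (2Z,4R)-2-[(4R,5R)-5-{[(tert-butyldimethylsilyl)oxy]methyl}-2,2-dimethyl-1,3-dioxolan-4-yl]hept-2-en-6-yn-4-ol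
Conditions: (R)-TRIP phosphoric acid (10 mol %), 4 Å MS, toluene, −20 → 0 °C
Reagents that add atoms: none
Why: Chiral phosphoric acid-catalysed propargylation with the allenylboronate proceeds by SE2′ transfer through a closed six-membered transition state, and the catalyst directs attack to the Re face of the aldehyde to set C2 as R, the remote dioxolane centres having little say.

**Step 9**
Reactants: 11 homopropargylic alcohol
Product: 13 (2Z,4R,6E)-7-iodo-6-methyl-2-[(4R,5R)-5-{[(tert-butyldimethylsilyl)oxy]methyl}-2,2-dimethyl-1,3-dioxolan-4-yl]hepta-2,6-dien-4-ol, via alkenylalane 12 (not isolated)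
Conditions: AlMe3 (3.5 equiv), Cp2ZrCl2 (0.5 equiv), H2O (1 equiv), CH2Cl2, −25 → 0 °C; then I2, THF, −30 → 0 °C
Reagents that add atoms: trimethylaluminium, C[Al](C)C; iodine, II
Why: Negishi carboalumination adds methyl (C15) to C4 and aluminium to C5 in a syn fashion and iodinolysis proceeds with retention to give the E-iodide; the free alcohol is carried as its aluminium alkoxide and the water-accelerated low-temperature variant limits exposure of the acetonide to the Lewis acid.

**Step 10**
Reactants: 13 iodo alcohol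
Product: 14 (2Z,4R,6E)-7-iodo-6-methyl-2-[(4R,5R)-5-{[(tert-butyldimethylsilyl)oxy]methyl}-2,2-dimethyl-1,3-dioxolan-4-yl]hepta-2,6-dien-4-yl acetate
Conditions: Ac2O, pyridine, DMAP (cat.), CH2Cl2, 0 °C → rt
Reagents that add atoms: acetic anhydride, CC(=O)OC(C)=O
Why: Standard acetylation installs at C2 the ester the target bears, which survives all later steps and removes one hydroxyl from the late differentiation.

**Step 11**
Reactants: 14 vinyl iodide; 15 acrolein
Product: 16 (3S,4E,7R,8Z)-3-hydroxy-5-methyl-9-[(4R,5R)-5-{[(tert-butyldimethylsilyl)oxy]methyl}-2,2-dimethyl-1,3-dioxolan-4-yl]deca-1,4,8-trien-7-yl acetate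
Conditions: CrCl2 (4 equiv), NiCl2 (2 mol %), N-[2-(4-isopropyl-4,5-dihydro-1,3-oxazol-2-yl)-6-methylphenyl]methanesulfonamide (4.4 equiv, the enantiomer found in a screen to give 16), Et3N, THF, rt; acrolein (3 equiv)
Reagents that add atoms: none
Why: In this asymmetric Nozaki–Hiyama–Kishi coupling, zerovalent nickel formed in situ inserts into the C–I bond and hands the alkenyl group to chromium, and the alkenylchromium carrying the chiral sulfonamide ligand adds 1,2 to the Re face of acrolein to set C6 (S at the carbinol stage) with retention of the E geometry; acetate, acetonide and silyl ether are tolerated.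

**Step 12**
Reactants: 17 2-(bromomethyl)acrylic acid
Product: 18 2-[(phenylsulfonyl)methyl]acrylic acid
Conditions: PhSO2Na (2 equiv), MeOH, reflux; then dilute HCl
Reagents that add atoms: sodium benzenesulfinate, [Na+].[O-]S(=O)c1ccccc1
Why: S-Alkylation of the sulfinate by the allylic bromide gives the allyl sulfone, the direct and the SN2′ pathway leading to the same product.

**Step 13**
Reactants: 16 allylic alcohol; 18 sulfone acid
Product: 19 (3S,4E,7R,8Z)-7-acetoxy-5-methyl-9-[(4R,5R)-5-{[(tert-butyldimethylsilyl)oxy]methyl}-2,2-dimethyl-1,3-dioxolan-4-yl]deca-1,4,8-trien-3-yl 2-[(phenylsulfonyl)methyl]acrylate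
Conditions: DIC, 4-(dimethylamino)pyridinium p-toluenesulfonate (cat.), CH2Cl2, 0 °C → rt
Reagents that add atoms: none
Why: Carbodiimide (Steglich-type) esterification acylates the C6 hydroxyl with retention, and the DMAP salt keeps the concentration of free nucleophilic amine low so that addition–elimination at the sulfonylmethyl acrylate is avoided.

**Step 14**
Reactants: 19 diene ester
Product: 20 (5R)-5-[(1E,4R,5Z)-4-acetoxy-2-methyl-6-{(4R,5R)-5-{[(tert-butyldimethylsilyl)oxy]methyl}-2,2-dimethyl-1,3-dioxolan-4-yl}hepta-1,5-dien-1-yl]-3-[(phenylsulfonyl)methyl]furan-2(5H)-one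
Conditions: second-generation Grubbs catalyst [RuCl2(H2IMes)(PCy3)(=CHPh)] (10 mol %), toluene (5 mM), 80 °C, argon sparge
Reagents that add atoms: none
Why: Ring-closing metathesis between the monosubstituted C7 vinyl group and the acrylate closes the five-membered butenolide (C7=C11) with loss of ethylene; the two trisubstituted alkenes are inert and closure onto C1 would need a trans alkene in a seven-membered ring, and C6 keeps its geometry (its descriptor becomes R by priority only).

**Step 15**
Reactants: 20 butenolide silyl ether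
Product: 21 (5R)-5-[(1E,4R,5Z)-4-acetoxy-6-{(4R,5R)-5-(hydroxymethyl)-2,2-dimethyl-1,3-dioxolan-4-yl}-2-methylhepta-1,5-dien-1-yl]-3-[(phenylsulfonyl)methyl]furan-2(5H)-one
Conditions: HF·pyridine, pyridine, THF, 0 °C → rt
Reagents that add atoms: none
Why: Buffered HF·pyridine cleaves the primary silyl ether; weakly acidic fluoride is chosen because the butenolide C6–H is vinylogously acidic and basic fluoride would risk epimerisation, while acetonide and acetate are stable.

**Step 16**
Reactants: 21 primary alcohol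
Product: 23 (4S,5R)-5-[(2Z,4R,6E)-4-acetoxy-6-methyl-7-{(2R)-5-oxo-4-[(phenylsulfonyl)methyl]-2,5-dihydrofuran-2-yl}hepta-2,6-dien-2-yl]-2,2-dimethyl-1,3-dioxolane-4-carboxylic acid, via aldehyde 22 (not isolated)
Conditions: TEMPO (20 mol %), PhI(OAc)2 (2.5 equiv), MeCN/H2O (1:1), rt
Reagents that add atoms: water, O
Why: Oxoammonium-mediated oxidation takes the primary alcohol through the aldehyde hydrate to the acid under near-neutral conditions that leave alkenes, allyl sulfone and butenolide alone; any epimerisation at C8 is irrelevant because C8 becomes a radical centre.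

**Step 17**
Reactants: 23 carboxylic acid
Product: 24 1,3-dioxoisoindolin-2-yl (4S,5R)-5-[(2Z,4R,6E)-4-acetoxy-6-methyl-7-{(2R)-5-oxo-4-[(phenylsulfonyl)methyl]-2,5-dihydrofuran-2-yl}hepta-2,6-dien-2-yl]-2,2-dimethyl-1,3-dioxolane-4-carboxylate
Conditions: N-hydroxyphthalimide, DIC, CH2Cl2, 0 °C → rt; filtered and used promptly
Reagents that add atoms: N-hydroxyphthalimide, ON1C(=O)c2ccccc2C1=O
Why: Carbodiimide coupling with the acidic N-hydroxyphthalimide needs no added base, so the redox-active ester forms without endangering C6 or the allyl sulfone.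

**Step 18**
Reactants: 24 redox-active ester
Product: 25 (2R,6R,7S,8R,9R)-2-acetoxy-8,9-(isopropylidenedioxy)germacra-1(10)Z,4E,11(13)-trien-12,6-olide
Conditions: undivided cell, Zn anode, reticulated vitreous carbon cathode, n-Bu4NPF6 (0.1 M), DMF, constant current (2.2 F/mol) at the first reduction wave of the ester, 24 added by syringe pump (final 2 mM), rt, argon; aq NH4Cl work-up
Reagents that add atoms: none
Why: Proposed new method: one electron from the cathode breaks the N–O bond of the phthalimide ester, CO2 is lost, and the nucleophilic α,β-dioxygenated C8 dioxolan-4-yl radical adds to C7, the electron-poor β-carbon of the butenolide, giving a C11 radical that ejects the phenylsulfonyl radical from C13 by β-scission; this radical is reduced to sulfinate, so two electrons are used per molecule and the zinc ions from the anode bind the phthalimide and sulfinate anions. The closest known reactions are intermolecular electroreductive decarboxylative conjugate additions of redox-active esters and radical allylations with 2-(sulfonylmethyl)acrylates; closure of a ten-membered carbocycle in this way is not known. The ring closes in a 10-exo-trig mode (new bond C7–C8, carbocycle C1–C10), the lactone ring being already in place. C8 is controlled by the dioxolane, whose radical is trapped on the face anti to the C9 substituent so that C7–C8 ends up trans to C9–C10 (8R) whichever C8 epimer of the ester is used; C7 is controlled by attack on the butenolide face opposite the C5–C6 bond, which gives the trans-fused lactone (7S). The step needs cyclisation to win over further reduction, hydrogen transfer from C2–H or C6–H and dimerisation of the radical, which slow addition at low concentration and the two preformed trisubstituted alkenes (Z at C1=C10, E at C4=C5) should favour by holding C8 near C7; the facial choice at C7 is the least secured element.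

**Step 19**
Reactants: 25 macrocyclic acetonide
Product: 26 (2R,6R,7R,8R,9R)-2-acetoxy-8,9-dihydroxygermacra-1(10)Z,4E,11(13)-trien-12,6-olide
Conditions: AcOH/H2O (4:1), 45 °C
Reagents that add atoms: none
Why: Acid-catalysed acetal hydrolysis opens the strained trans-fused dioxolane under conditions mild enough for the allylic acetate and the methylene lactone.

**Step 20**
Reactants: 26 diol
Product: 27 (2R,6R,7R,8R,9R)-2,9-diacetoxy-8-hydroxygermacra-1(10)Z,4E,11(13)-trien-12,6-olide
Conditions: Ac2O (1.05 equiv), Et3N, DMAP (cat.), CH2Cl2, −40 °C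
Reagents that add atoms: acetic anhydride, CC(=O)OC(C)=O
Why: Kinetically controlled monoacetylation at low temperature should favour the allylic O9 hydroxyl next to the flat C10 over the O8 hydroxyl, which is flanked by the ring-fusion carbon C7 and by C9.

**Step 21**
Reactants: 27 hydroxy diacetate; 28 angelic acid
Product: 30 (2R,6R,7S,8R,9R)-2,9-diacetoxy-8-angeloyloxygermacra-1(10)Z,4E,11(13)-trien-12,6-olide (CNP0499619.1), via mixed anhydride 29 (not isolated)
Conditions: 28, 2,4,6-trichlorobenzoyl chloride, Et3N, toluene, rt; then 27, toluene, 80 °C (no DMAP)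
Reagents that add atoms: none
Why: Yamaguchi esterification through the preformed mixed anhydride acylates the hindered O8 hydroxyl, and leaving out DMAP avoids isomerisation of the angelate to the tiglate and limits acetyl migration and translactonisation to O8.

**Compound list**

1 | (−)-2,3-O-isopropylidene-D-threitol, [(4R,5R)-2,2-dimethyl-1,3-dioxolane-4,5-diyl]dimethanol | OC[C@H]1OC(C)(C)O[C@@H]1CO | starting material
2 | [(4R,5R)-5-{[(tert-butyldimethylsilyl)oxy]methyl}-2,2-dimethyl-1,3-dioxolan-4-yl]methanol | OC[C@H]1OC(C)(C)O[C@@H]1CO[Si](C)(C)C(C)(C)C | intermediate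
3 | (4S,5R)-5-{[(tert-butyldimethylsilyl)oxy]methyl}-2,2-dimethyl-1,3-dioxolane-4-carbaldehyde (aldehyde carbon = C10) | O=C[C@H]1OC(C)(C)O[C@@H]1CO[Si](C)(C)C(C)(C)C | intermediate
4 | tert-butyl{[(4R,5R)-5-(2,2-dibromoethenyl)-2,2-dimethyl-1,3-dioxolan-4-yl]methoxy}dimethylsilane | BrC(Br)=C[C@H]1OC(C)(C)O[C@@H]1CO[Si](C)(C)C(C)(C)C | intermediate
5 | lithium acetylide of the 5-ethynyl dioxolane (C1–Li) | [Li]C#C[C@H]1OC(C)(C)O[C@@H]1CO[Si](C)(C)C(C)(C)C | intermediate
6 | methyl 3-[(4R,5R)-5-{[(tert-butyldimethylsilyl)oxy]methyl}-2,2-dimethyl-1,3-dioxolan-4-yl]prop-2-ynoate | COC(=O)C#C[C@H]1OC(C)(C)O[C@@H]1CO[Si](C)(C)C(C)(C)C | intermediate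
7 | methyl (2Z)-3-[(4R,5R)-5-{[(tert-butyldimethylsilyl)oxy]methyl}-2,2-dimethyl-1,3-dioxolan-4-yl]but-2-enoate | COC(=O)/C=C(/C)[C@H]1OC(C)(C)O[C@@H]1CO[Si](C)(C)C(C)(C)C | intermediate
8 | (2Z)-3-[(4R,5R)-5-{[(tert-butyldimethylsilyl)oxy]methyl}-2,2-dimethyl-1,3-dioxolan-4-yl]but-2-en-1-ol | OC/C=C(/C)[C@H]1OC(C)(C)O[C@@H]1CO[Si](C)(C)C(C)(C)C | intermediate
9 | (2Z)-3-[(4R,5R)-5-{[(tert-butyldimethylsilyl)oxy]methyl}-2,2-dimethyl-1,3-dioxolan-4-yl]but-2-enal (aldehyde carbon = C2) | O=C/C=C(/C)[C@H]1OC(C)(C)O[C@@H]1CO[Si](C)(C)C(C)(C)C | intermediate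
10 | allenylboronic acid pinacol ester | C=C=CB1OC(C)(C)C(C)(C)O1 | starting material
11 | (2Z,4R)-2-[(4R,5R)-5-{[(tert-butyldimethylsilyl)oxy]methyl}-2,2-dimethyl-1,3-dioxolan-4-yl]hept-2-en-6-yn-4-ol | C#CC[C@@H](O)/C=C(/C)[C@H]1OC(C)(C)O[C@@H]1CO[Si](C)(C)C(C)(C)C | intermediate
12 | (E)-alkenyldimethylalane at C5 with the C2 oxygen as its dimethylaluminium alkoxide | C[Al](C)/C=C(\C)C[C@@H](O[Al](C)C)/C=C(/C)[C@H]1OC(C)(C)O[C@@H]1CO[Si](C)(C)C(C)(C)C | intermediate
13 | (2Z,4R,6E)-7-iodo-6-methyl-2-[(4R,5R)-5-{[(tert-butyldimethylsilyl)oxy]methyl}-2,2-dimethyl-1,3-dioxolan-4-yl]hepta-2,6-dien-4-ol | I/C=C(\C)C[C@@H](O)/C=C(/C)[C@H]1OC(C)(C)O[C@@H]1CO[Si](C)(C)C(C)(C)C | intermediate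
14 | (2Z,4R,6E)-7-iodo-6-methyl-2-[(4R,5R)-5-{[(tert-butyldimethylsilyl)oxy]methyl}-2,2-dimethyl-1,3-dioxolan-4-yl]hepta-2,6-dien-4-yl acetate | I/C=C(\C)C[C@@H](OC(C)=O)/C=C(/C)[C@H]1OC(C)(C)O[C@@H]1CO[Si](C)(C)C(C)(C)C | intermediate
15 | acrolein | C=CC=O | starting material
16 | (3S,4E,7R,8Z)-3-hydroxy-5-methyl-9-[(4R,5R)-5-{[(tert-butyldimethylsilyl)oxy]methyl}-2,2-dimethyl-1,3-dioxolan-4-yl]deca-1,4,8-trien-7-yl acetate (C6 carbinol) | O[C@@H](C=C)/C=C(\C)C[C@@H](OC(C)=O)/C=C(/C)[C@H]1OC(C)(C)O[C@@H]1CO[Si](C)(C)C(C)(C)C | intermediate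
17 | 2-(bromomethyl)acrylic acid | C=C(CBr)C(=O)O | starting material
18 | 2-[(phenylsulfonyl)methyl]acrylic acid | C=C(CS(=O)(=O)c1ccccc1)C(=O)O | intermediate
19 | (3S,4E,7R,8Z)-7-acetoxy-5-methyl-9-[(4R,5R)-5-{[(tert-butyldimethylsilyl)oxy]methyl}-2,2-dimethyl-1,3-dioxolan-4-yl]deca-1,4,8-trien-3-yl 2-[(phenylsulfonyl)methyl]acrylate | C=C(CS(=O)(=O)c1ccccc1)C(=O)O[C@@H](C=C)/C=C(\C)C[C@@H](OC(C)=O)/C=C(/C)[C@H]1OC(C)(C)O[C@@H]1CO[Si](C)(C)C(C)(C)C | intermediate
20 | (5R)-5-[(1E,4R,5Z)-4-acetoxy-2-methyl-6-{(4R,5R)-5-{[(tert-butyldimethylsilyl)oxy]methyl}-2,2-dimethyl-1,3-dioxolan-4-yl}hepta-1,5-dien-1-yl]-3-[(phenylsulfonyl)methyl]furan-2(5H)-one | O=C1O[C@@H](C=C1CS(=O)(=O)c1ccccc1)/C=C(\C)C[C@@H](OC(C)=O)/C=C(/C)[C@H]1OC(C)(C)O[C@@H]1CO[Si](C)(C)C(C)(C)C | intermediate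
21 | (5R)-5-[(1E,4R,5Z)-4-acetoxy-6-{(4R,5R)-5-(hydroxymethyl)-2,2-dimethyl-1,3-dioxolan-4-yl}-2-methylhepta-1,5-dien-1-yl]-3-[(phenylsulfonyl)methyl]furan-2(5H)-one | O=C1O[C@@H](C=C1CS(=O)(=O)c1ccccc1)/C=C(\C)C[C@@H](OC(C)=O)/C=C(/C)[C@H]1OC(C)(C)O[C@@H]1CO | intermediate
22 | corresponding dioxolane-4-carbaldehyde (C8 formyl) | O=C1O[C@@H](C=C1CS(=O)(=O)c1ccccc1)/C=C(\C)C[C@@H](OC(C)=O)/C=C(/C)[C@H]1OC(C)(C)O[C@@H]1C=O | intermediate
23 | (4S,5R)-5-[(2Z,4R,6E)-4-acetoxy-6-methyl-7-{(2R)-5-oxo-4-[(phenylsulfonyl)methyl]-2,5-dihydrofuran-2-yl}hepta-2,6-dien-2-yl]-2,2-dimethyl-1,3-dioxolane-4-carboxylic acid | O=C1O[C@@H](C=C1CS(=O)(=O)c1ccccc1)/C=C(\C)C[C@@H](OC(C)=O)/C=C(/C)[C@H]1OC(C)(C)O[C@@H]1C(=O)O | intermediate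
24 | N-acyloxyphthalimide (1,3-dioxoisoindolin-2-yl ester) of 23, the key-step precursor | O=C1O[C@@H](C=C1CS(=O)(=O)c1ccccc1)/C=C(\C)C[C@@H](OC(C)=O)/C=C(/C)[C@H]1OC(C)(C)O[C@@H]1C(=O)ON1C(=O)c2ccccc2C1=O | intermediate
25 | (2R,6R,7S,8R,9R)-2-acetoxy-8,9-(isopropylidenedioxy)germacra-1(10)Z,4E,11(13)-trien-12,6-olide, the key-step product | C=C1C(=O)O[C@@H]2/C=C(\C)C[C@@H](OC(C)=O)/C=C(/C)[C@H]3OC(C)(C)O[C@@H]3[C@@H]12 | intermediate
26 | (2R,6R,7R,8R,9R)-2-acetoxy-8,9-dihydroxygermacra-1(10)Z,4E,11(13)-trien-12,6-olide | C=C1C(=O)O[C@@H]2/C=C(\C)C[C@@H](OC(C)=O)/C=C(/C)[C@@H](O)[C@H](O)[C@@H]12 | intermediate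
27 | (2R,6R,7R,8R,9R)-2,9-diacetoxy-8-hydroxygermacra-1(10)Z,4E,11(13)-trien-12,6-olide | C=C1C(=O)O[C@@H]2/C=C(\C)C[C@@H](OC(C)=O)/C=C(/C)[C@@H](OC(C)=O)[C@H](O)[C@@H]12 | intermediate
28 | angelic acid, (Z)-2-methylbut-2-enoic acid | C/C=C(/C)C(=O)O | starting material
29 | angelic 2,4,6-trichlorobenzoic anhydride | C/C=C(/C)C(=O)OC(=O)c1c(Cl)cc(Cl)cc1Cl | intermediate
30 | (2R,6R,7S,8R,9R)-2,9-diacetoxy-8-angeloyloxygermacra-1(10)Z,4E,11(13)-trien-12,6-olide, CNP0499619.1 | C=C1C(=O)O[C@@H]2/C=C(\C)C[C@@H](OC(C)=O)/C=C(/C)[C@@H](OC(C)=O)[C@H](OC(=O)/C(C)=C\C)[C@@H]12 | target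

**Step count**

Total: 21 steps. Longest linear sequence: 20 steps (steps 1–11 and 13–21); step 12 is a one-step side branch.

**Steps most likely to fail**

1. Step 18 (proposed new method). The ten-membered closure may lose to further reduction of the radical, to hydrogen transfer from C2–H or C6–H, or to dimerisation, and attack may occur on the wrong face of C7. The fallback uses known chemistry and forms the ring at C6–C7 by an intramolecular chromium-mediated allylation; it sets out from 13 and comes back at 25. In it the carbon that the main route sacrifices becomes C7, and acrolein is not used.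
 - Palladium-catalysed formylation of 13 (Pd(PPh3)4, CO, Bu3SnH) should give the (E)-hydroxy enal F1, with C6 as the aldehyde carbon.
 - Acetylation gives the acetoxy enal F2, and HF·pyridine frees the primary alcohol F3.
 - Dess–Martin oxidation gives the dialdehyde F4.
 - A Morita–Baylis–Hillman reaction with methyl acrylate and DABCO, at the more electrophilic α-alkoxy aldehyde, gives the adduct F5.
 - NBS/Me2S converts F5 with allylic transposition into the (Z)-2-(bromomethyl)enoate F6.
 - CrCl2 in THF at high dilution then adds the allylchromium through C7 to the C6 aldehyde, and the alkoxide lactonises onto the methyl ester to give 25.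
 - The closed Zimmerman–Traxler transition state of γ-substituted allylchromium reagents is expected to favour the trans lactone, with the C8 stereocentre choosing the face; this would have to be checked.

2. Step 11. Facial discrimination on the small, unhindered acrolein may be poor, and the enal may oligomerise. The fallback replaces asymmetric C–C bond formation by a kinetic resolution; it sets out from 14 and comes back at 16. Ligand-free NiCl2/CrCl2 coupling with acrolein should give the C6-epimeric carbinol mixture F7. A lipase (Amano PS or CAL-B) with vinyl acetate is expected to acylate the 6R epimer, in which the large alkenyl and the medium vinyl group are placed as in the fast-reacting enantiomers of simple secondary alcohols, giving the 6R acetate F8. The 6S alcohol 16 is left untouched and separated.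

3. Step 20. The acetyl group may go to O8 or to both oxygens, or migrate from O9 to O8. The fallback inverts the order of acylation; it sets out from 26 and comes back at 30. If O8–H proves the more reactive hydroxyl, one equivalent of the angelic mixed anhydride 29 (toluene, no DMAP) is used first to give the 8-angelate 9-alcohol F9. Acetylation of the remaining O9–H (Ac2O, DMAP, low temperature) then gives 30.

**Further compounds**

F1 | step 18 | (2E,5R,6Z)-5-hydroxy-3-methyl-7-[(4R,5R)-5-{[(tert-butyldimethylsilyl)oxy]methyl}-2,2-dimethyl-1,3-dioxolan-4-yl]octa-2,6-dienal | O=C/C=C(\C)C[C@@H](O)/C=C(/C)[C@H]1OC(C)(C)O[C@@H]1CO[Si](C)(C)C(C)(C)C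
F2 | step 18 | acetate of F1 at the C2 oxygen | O=C/C=C(\C)C[C@@H](OC(C)=O)/C=C(/C)[C@H]1OC(C)(C)O[C@@H]1CO[Si](C)(C)C(C)(C)C
F3 | step 18 | desilylated primary alcohol of F2 | O=C/C=C(\C)C[C@@H](OC(C)=O)/C=C(/C)[C@H]1OC(C)(C)O[C@@H]1CO
F4 | step 18 | dialdehyde (C6 enal and C7 dioxolane carbaldehyde) | O=C/C=C(\C)C[C@@H](OC(C)=O)/C=C(/C)[C@H]1OC(C)(C)O[C@@H]1C=O
F5 | step 18 | Morita–Baylis–Hillman adduct, methyl 2-[hydroxy(dioxolanyl)methyl]acrylate (C7 carbinol, both epimers) | O=C/C=C(\C)C[C@@H](OC(C)=O)/C=C(/C)[C@H]1OC(C)(C)O[C@@H]1C(O)C(=C)C(=O)OC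
F6 | step 18 | methyl (Z)-2-(bromomethyl)-3-(dioxolanyl)acrylate bearing the C6 enal | O=C/C=C(\C)C[C@@H](OC(C)=O)/C=C(/C)[C@H]1OC(C)(C)O[C@@H]1/C=C(\CBr)C(=O)OC
F7 | step 11 | C6-epimeric mixture of carbinol 16 | OC(C=C)/C=C(\C)C[C@@H](OC(C)=O)/C=C(/C)[C@H]1OC(C)(C)O[C@@H]1CO[Si](C)(C)C(C)(C)C
F8 | step 11 | acetate of the 6R epimer of 16 | CC(=O)O[C@H](C=C)/C=C(\C)C[C@@H](OC(C)=O)/C=C(/C)[C@H]1OC(C)(C)O[C@@H]1CO[Si](C)(C)C(C)(C)C
F9 | step 20 | (2R,6R,7S,8R,9R)-2-acetoxy-8-angeloyloxy-9-hydroxygermacra-1(10)Z,4E,11(13)-trien-12,6-olide | C=C1C(=O)O[C@@H]2/C=C(\C)C[C@@H](OC(C)=O)/C=C(/C)[C@@H](O)[C@H](OC(=O)/C(C)=C\C)[C@@H]12
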